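The flavone is cut at C2–C1′, between pyranone ring C and pyrogallol ring B. C2 is by nature the acceptor end of the vinylogous ester O1–C2=C3–C4=O. Flanked by O1 and the C3 methoxy group, it also carries the only C–H of ring C, and that C–H is acidic. A hindered zinc amide therefore reverses its polarity. A Negishi coupling in the same flask then joins it to the bromine-bearing carbon of tribenzylated 5-bromopyrogallol, itself an acceptor carbon. The precursor is a plain 2-unsubstituted 3,5,7,8-tetramethoxychromone. Its para 5,8-dimethoxy pair is the latent ring A hydroquinone, released through the 5,8-quinone and one final hydrogenation that also removes the benzyl groups.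

Key step: step 4

Remark: the target has no stereocentre and no configurationally stable axis, so it is achiral and no step has to control configuration. Compounds 1, 2 and 7 are taken as catalogue chemicals.

Step 1
Reactants: 1 1,2,3,5-tetramethoxybenzene; 2 methoxyacetyl chloride
Product: 4 1-(2-hydroxy-3,4,6-trimethoxyphenyl)-2-methoxyethan-1-one, via pentamethoxy ketone 3 (not isolated)
Conditions: AlCl3 (excess), Et2O, 0 °C to reflux; then 2 M HCl
Reagents that add atoms: none
Why: Friedel–Crafts acylation can only strike the two equivalent free positions of 1, each activated by two ortho and one para methoxy group, and the aluminium chelate of ketone 3 then loses the methyl group of the C2 ether, which is squeezed between the acyl group and the C3 methoxy group, in a chelation-assisted ortho-demethylation that should leave the less strained C6 ether and the aliphatic ether intact.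

Step 2
Reactants: 4 1-(2-hydroxy-3,4,6-trimethoxyphenyl)-2-methoxyethan-1-one
Product: 6 3,5,7,8-tetramethoxy-4H-chromen-4-one, via enaminone 5 (not isolated)
Conditions: DMF dimethyl acetal, toluene, 100 °C; then conc. HCl, CH2Cl2, rt
Reagents that add atoms: N,N-dimethylformamide dimethyl acetal, COC(OC)N(C)C
Why: The methylene group between the ketone and the methoxy group condenses with the amide acetal to enaminone 5, and acid then triggers conjugate addition of the ortho phenol and loss of dimethylamine (enaminone route to chromones, 6-endo-trig addition–elimination), which installs C2 as an unsubstituted CH.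

Step 3
Reactants: 7 5-bromobenzene-1,2,3-triol
Product: 8 1,2,3-tris(benzyloxy)-5-bromobenzene
Conditions: BnBr, K2CO3, DMF, 60 °C, N2
Reagents that add atoms: benzyl bromide, BrCc1ccccc1
Why: Williamson ether synthesis of the three phenoxides with a reactive benzylic halide, run under nitrogen because pyrogallol anions autoxidise, leaves the aryl bromide untouched.

Step 4
Reactants: 6 3,5,7,8-tetramethoxy-4H-chromen-4-one; 8 1,2,3-tris(benzyloxy)-5-bromobenzene
Product: 10 2-[3,4,5-tris(benzyloxy)phenyl]-3,5,7,8-tetramethoxy-4H-chromen-4-one, via chromon-2-ylzinc chloride 9 (not isolated)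
Conditions: TMPZnCl·LiCl, THF, 25 °C; then 8, Pd(OAc)2 (cat.), SPhos (cat.), THF, 50 °C
Reagents that add atoms: 2,2,6,6-tetramethylpiperidin-1-ylzinc chloride lithium chloride complex, CC1(C)CCCC(C)(C)N1[Zn]Cl.[Li+].[Cl-] (its zinc and chloride are carried only by intermediate 9, not by 10)
Why: The hindered amide base removes the C2–H of ring C, which is acidified by the adjacent O1 and the C3 methoxy group (both can also hold the zinc), so the natural acceptor carbon of the O1–C2=C3–C4=O vinylogous ester becomes the alkenylzinc donor 9; oxidative addition of Pd(0)/SPhos into the C–Br bond of 8, transmetalation from 9 and reductive elimination then form C2–C1′. The closest known reaction type is the directed C–H zincation of chromones followed by Negishi cross-coupling with aryl halides, which is established as a way to flavones. No ring is closed and no stereocentre is created. The step needs selectivity for C2–H over C6–H of ring A and over nucleophilic opening of the pyranone: C3 is blocked by its methoxy group, the mild zinc amide should not metalate a simple dimethoxyarene C–H at 25 °C, and the bulk of the amide suppresses conjugate addition at C2. β-Elimination from 9 is excluded because loss of the C3 methoxide would give a six-membered cycloalkyne, and the ketone, the methyl ethers and the benzyl ethers tolerate organozinc chemistry, while bromide 8 is added only after the zincation.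

Step 5
Reactants: 10 2-[3,4,5-tris(benzyloxy)phenyl]-3,5,7,8-tetramethoxy-4H-chromen-4-one
Product: 11 2-[3,4,5-tris(benzyloxy)phenyl]-3,7-dimethoxy-4H-chromene-4,5,8-trione
Conditions: (NH4)2Ce(NO3)6, MeCN/CH2Cl2/H2O, 0 °C
Reagents that add atoms: water, O
Why: In this cerium(IV) oxidative demethylation of a para-dimethoxyarene, ring A, the only ring with a para pair of ether oxygens (C5 and C8) and thus the easiest to oxidise, loses two electrons, takes up water at C5 and C8 and expels two molecules of methanol to give the p-quinone, while the 1,2,3-trioxygenated ring B, the plain benzyl ethers and the C3 and C7 methyl ethers should persist at 0 °C.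

Step 6
Reactants: 11 2-[3,4,5-tris(benzyloxy)phenyl]-3,7-dimethoxy-4H-chromene-4,5,8-trione
Product: 13 5,8-dihydroxy-3,7-dimethoxy-2-(3,4,5-trihydroxyphenyl)-4H-chromen-4-one, via hydroquinone tribenzyl ether 12 (not isolated)
Conditions: H2 (1 atm), Pd/C, THF/MeOH, rt; filtration and concentration under argon
Reagents that add atoms: none
Why: Catalytic hydrogenation first reduces the quinone to hydroquinone 12 and hydrogenolysis then cleaves the three aryl benzyl ethers, while the methyl ethers and the tetrasubstituted C2=C3 bond of the vinylogous ester are inert under one atmosphere of hydrogen.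

Compound list
1 | 1,2,3,5-tetramethoxybenzene | COc1cc(OC)c(OC)c(OC)c1 | starting material
2 | methoxyacetyl chloride | COCC(=O)Cl | starting material
3 | 2-methoxy-1-(2,3,4,6-tetramethoxyphenyl)ethan-1-one | COCC(=O)c1c(OC)c(OC)c(OC)cc1OC | intermediate
4 | 1-(2-hydroxy-3,4,6-trimethoxyphenyl)-2-methoxyethan-1-one | COCC(=O)c1c(O)c(OC)c(OC)cc1OC | intermediate
5 | (Z)-3-(dimethylamino)-1-(2-hydroxy-3,4,6-trimethoxyphenyl)-2-methoxyprop-2-en-1-one (amino group trans to the carbonyl group; the geometry has no consequence) | CO/C(=C\N(C)C)C(=O)c1c(O)c(OC)c(OC)cc1OC | intermediate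
6 | 3,5,7,8-tetramethoxy-4H-chromen-4-one | COc1cc(OC)c2c(=O)c(OC)coc2c1OC | intermediate
7 | 5-bromobenzene-1,2,3-triol | Oc1cc(Br)cc(O)c1O | starting material
8 | 1,2,3-tris(benzyloxy)-5-bromobenzene | Brc1cc(OCc2ccccc2)c(OCc2ccccc2)c(OCc2ccccc2)c1 | intermediate
9 | chloro(3,5,7,8-tetramethoxy-4-oxo-4H-chromen-2-yl)zinc (as LiCl complex in THF) | COc1cc(OC)c2c(=O)c(OC)c([Zn]Cl)oc2c1OC | intermediate
10 | 2-[3,4,5-tris(benzyloxy)phenyl]-3,5,7,8-tetramethoxy-4H-chromen-4-one | COc1cc(OC)c2c(=O)c(OC)c(-c3cc(OCc4ccccc4)c(OCc4ccccc4)c(OCc4ccccc4)c3)oc2c1OC | intermediate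
11 | 2-[3,4,5-tris(benzyloxy)phenyl]-3,7-dimethoxy-4H-chromene-4,5,8-trione | COC1=CC(=O)C2=C(OC(=C(OC)C2=O)c3cc(OCc4ccccc4)c(OCc4ccccc4)c(OCc4ccccc4)c3)C1=O | intermediate
12 | 2-[3,4,5-tris(benzyloxy)phenyl]-5,8-dihydroxy-3,7-dimethoxy-4H-chromen-4-one | COc1cc(O)c2c(=O)c(OC)c(-c3cc(OCc4ccccc4)c(OCc4ccccc4)c(OCc4ccccc4)c3)oc2c1O | intermediate
13 | 5,8-dihydroxy-3,7-dimethoxy-2-(3,4,5-trihydroxyphenyl)-4H-chromen-4-one (5,8,3',4',5'-pentahydroxy-3,7-dimethoxyflavone, achiral) | COc1cc(O)c2c(=O)c(OC)c(-c3cc(O)c(O)c(O)c3)oc2c1O | target

Total step count: 6. Longest linear sequence: 5 steps (1, 2, 4, 5, 6).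

Steps most likely to fail

Step 4. The zincation may stay incomplete on the electron-rich chromone or stray to C6–H of ring A. Transmetalation and reductive elimination at the crowded C2 next to the C3 methoxy group may also be slow, so that protodezincation and homocoupling take over. The fallback sets out from 6 and 8, comes back at 10, and uses C2 in its innate acceptor role.
- Bromide 8 is converted with magnesium in THF into [3,4,5-tris(benzyloxy)phenyl]magnesium bromide F1.
- F1 is added to 6 in a copper-catalysed conjugate addition in the presence of Me3SiCl (CuBr·SMe2 cat., THF, −40 °C). This should give racemic 2-[3,4,5-tris(benzyloxy)phenyl]-3,5,7,8-tetramethoxy-4-(trimethylsilyloxy)-2H-chromene F2.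
- Oxidation of this silyl enol ether with DDQ (hydride abstraction from C2–H, then loss of the silyl group) restores the C2=C3 bond and delivers 10.

Step 5. Electron transfer from ring B, benzylic oxidation with loss of benzyl groups, or hydrolysis of the C7 vinylogous ester of the quinone may compete with the clean oxidation of ring A. The fallback sets out from 6 and comes back at 13. It moves the oxidative demethylation ahead of the coupling, where neither ring B nor a benzyl ether is present.
- Chromone 6 is oxidised with cerium(IV) ammonium nitrate to 3,7-dimethoxy-4H-chromene-4,5,8-trione F3.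
- F3 is reduced with aqueous Na2S2O4 to 5,8-dihydroxy-3,7-dimethoxy-4H-chromen-4-one F4.
- F4 is benzylated (BnBr, K2CO3, DMF, 70 °C) to 5,8-bis(benzyloxy)-3,7-dimethoxy-4H-chromen-4-one F5.
- Zincation with TMPZnCl·LiCl gives [5,8-bis(benzyloxy)-3,7-dimethoxy-4-oxo-4H-chromen-2-yl]zinc chloride F6.
- Negishi coupling of F6 with 8 gives 5,8-bis(benzyloxy)-2-[3,4,5-tris(benzyloxy)phenyl]-3,7-dimethoxy-4H-chromen-4-one F7.
- Hydrogenolysis of F7 (H2, Pd/C) leads directly to 13.

Step 1. The methoxyacetyl cation may lose carbon monoxide, which would lead to methoxymethylation of the arene. The Lewis acid may also cleave the less hindered C6 ether or both ortho ethers. The fallback sets out from 1 and comes back at 4. It separates C–C bond formation from the demethylation.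
- Compound 1 is lithiated with n-BuLi (THF, 0 °C) at the position between two methoxy groups to (2,3,4,6-tetramethoxyphenyl)lithium F8.
- F8 is acylated with N,2-dimethoxy-N-methylacetamide to give ketone 3, now isolated.
- BCl3 (CH2Cl2, −78 to 0 °C) then removes the sterically compressed C2 methyl group under chelation control to give 4.

Further compounds
F1 | step 4 | [3,4,5-tris(benzyloxy)phenyl]magnesium bromide | Br[Mg]c1cc(OCc2ccccc2)c(OCc2ccccc2)c(OCc2ccccc2)c1
F2 | step 4 | 2-[3,4,5-tris(benzyloxy)phenyl]-3,5,7,8-tetramethoxy-4-(trimethylsilyloxy)-2H-chromene (racemic at C2) | COC1=C(O[Si](C)(C)C)c2c(OC)cc(OC)c(OC)c2OC1c3cc(OCc4ccccc4)c(OCc4ccccc4)c(OCc4ccccc4)c3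
F3 | step 5 | 3,7-dimethoxy-4H-chromene-4,5,8-trione | COC1=CC(=O)C2=C(OC=C(OC)C2=O)C1=O
F4 | step 5 | 5,8-dihydroxy-3,7-dimethoxy-4H-chromen-4-one | COc1cc(O)c2c(=O)c(OC)coc2c1O
F5 | step 5 | 5,8-bis(benzyloxy)-3,7-dimethoxy-4H-chromen-4-one | COc1cc(OCc3ccccc3)c2c(=O)c(OC)coc2c1OCc4ccccc4
F6 | step 5 | [5,8-bis(benzyloxy)-3,7-dimethoxy-4-oxo-4H-chromen-2-yl]zinc chloride | COc1cc(OCc3ccccc3)c2c(=O)c(OC)c([Zn]Cl)oc2c1OCc4ccccc4
F7 | step 5 | 5,8-bis(benzyloxy)-2-[3,4,5-tris(benzyloxy)phenyl]-3,7-dimethoxy-4H-chromen-4-one | COc1cc(OCc3ccccc3)c2c(=O)c(OC)c(-c5cc(OCc6ccccc6)c(OCc6ccccc6)c(OCc6ccccc6)c5)oc2c1OCc4ccccc4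
F8 | step 1 | (2,3,4,6-tetramethoxyphenyl)lithium | [Li]c1c(OC)c(OC)c(OC)cc1OC
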